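**Assumption:** the SMILES is read literally (cis-fused octahydroazulene, (E)-2-methylbut-2-enoate, 3R,3aS,4R,8R,8aR in azulene numbering), and methyl 3-oxocyclopent-1-ene-1-carboxylate is taken as a purchasable building block.

## Retrosynthetic overview

1. Target ⇐ aryl silyl ether cleavage ⇐ ring-closing metathesis of a cis-1,2-disubstituted cyclopentane diene that already carries both esters; the seven-membered ring is formed last.
2. Diene ⇐ CBS reduction and tigloylation of a vinyl ketone ⇐ vinyl Grignard opening of a cis-fused γ-lactone and aroylation of the freed secondary alcohol.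
3. Hydroxy lactone ⇐ exo-face isopropylcerium addition to a bicyclic keto lactone ⇐ Brown methallylboration of a cyclopentane aldehyde, then lactonisation (a temporary second ring).
4. Aldehyde ⇐ ozonolysis ⇐ enolate methylation anti to vinyl ⇐ anti vinyl cuprate addition to a γ-silyloxy cyclopentenoate ⇐ CBS reduction of the purchased five-membered enone ester.
5. Side branches: chiral methallylborane from (−)-α-pinene, silyl-protected aroyl chloride from 4-hydroxybenzoic acid, tigloyl chloride from tiglic acid.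

## Route

**Step 1**
Reactants: 1 methyl 3-oxocyclopent-1-ene-1-carboxylate
Product: 2 methyl (R)-3-hydroxycyclopent-1-ene-1-carboxylate
Conditions: (S)-2-methyl-CBS-oxazaborolidine (10 mol %), catecholborane, toluene, −78 °C; MeOH, aq. NaHCO3
Reagents that add atoms: none
Why: Corey–Bakshi–Shibata 1,2-reduction in which the alkenyl flank acts as the large group, so the (S)-catalyst gives the (R)-carbinol, a temporary stereocentre that later steers the ring substituents.

**Step 2**
Reactants: 2 methyl (R)-3-hydroxycyclopent-1-ene-1-carboxylate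
Product: 3 methyl (R)-3-(triethylsilyloxy)cyclopent-1-ene-1-carboxylate
Conditions: TESCl, imidazole, CH2Cl2, 0 °C → rt
Reagents that add atoms: chlorotriethylsilane, CC[Si](Cl)(CC)CC
Why: Standard silylation of a secondary allylic alcohol; the bulky silyl ether shields one face of the enoate.

**Step 3**
Reactants: 3 methyl (R)-3-(triethylsilyloxy)cyclopent-1-ene-1-carboxylate
Product: 5 methyl (2R,3R)-3-(triethylsilyloxy)-2-vinylcyclopentane-1-carboxylate (C-1 epimers), via silyl ketene acetal 4 (not isolated)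
Conditions: CH2=CHMgBr, CuBr·SMe2 (20 mol %), TMSCl, THF, −78 → −40 °C; then aq. NH4Cl
Reagents that add atoms: vinylmagnesium bromide, C=C[Mg]Br
Why: Copper-catalysed, TMSCl-accelerated conjugate addition in which the vinyl group enters the β-carbon anti to the neighbouring silyloxy group, setting the future C-3a; the C-1 mixture is erased in the next step.

**Step 4**
Reactants: 5 methyl (2R,3R)-3-(triethylsilyloxy)-2-vinylcyclopentane-1-carboxylate
Product: 7 methyl (1R,2R,3R)-1-methyl-3-(triethylsilyloxy)-2-vinylcyclopentane-1-carboxylate, via lithium enolate 6 (not isolated)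
Conditions: LiN(iPr)2 (LDA), THF, −78 °C; then MeI, DMPU, −78 → −20 °C
Reagents that add atoms: iodomethane, CI
Why: Ester enolate alkylation in which MeI attacks the planar enolate anti to the adjacent vinyl group, so the quaternary centre (future C-8a) has its ester cis to the vinyl group.

**Step 5**
Reactants: 7 methyl (1R,2R,3R)-1-methyl-3-(triethylsilyloxy)-2-vinylcyclopentane-1-carboxylate
Product: 9 methyl (1R,2R,3R)-2-formyl-1-methyl-3-(triethylsilyloxy)cyclopentane-1-carboxylate, via ozonide 8 (not isolated)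
Conditions: O3, CH2Cl2, −78 °C; then PPh3, −78 °C → rt
Reagents that add atoms: ozone, [O-][O+]=O
Why: Ozonolysis with reductive work-up cleaves the only alkene; neutral conditions avoid epimerisation or β-elimination of the silyloxy aldehyde.

**Step 6**
Reactants: 10 (−)-α-pinene, (1S,5S)-2,6,6-trimethylbicyclo[3.1.1]hept-2-ene
Product: 11 diisopinocampheylborane derived from (−)-α-pinene
Conditions: BH3·SMe2, THF, 0 °C, 3 d (crystallisation)
Reagents that add atoms: borane dimethyl sulfide, C[S+](C)[BH3-]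
Why: Hydroboration from the face opposite the gem-dimethyl bridge; slow crystallisation of the dialkylborane upgrades its optical purity.

**Step 7**
Reactants: 11 diisopinocampheylborane derived from (−)-α-pinene
Product: 12 B-methoxydiisopinocampheylborane derived from (−)-α-pinene
Conditions: MeOH, Et2O, 0 °C → rt
Reagents that add atoms: methanol, CO
Why: Methanolysis of the B–H bond gives the storable borinate.

**Step 8**
Reactants: 12 B-methoxydiisopinocampheylborane derived from (−)-α-pinene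
Product: 13 B-(2-methylallyl)diisopinocampheylborane derived from (−)-α-pinene
Conditions: 2-methylallylmagnesium chloride, Et2O, −78 °C → rt; pentane, filtration of magnesium salts under argon
Reagents that add atoms: 2-methylallylmagnesium chloride, CC(=C)C[Mg]Cl
Why: Substitution of methoxide at boron by the Grignard reagent gives the salt-free Brown methallylborane, used as a solution.

**Step 9**
Reactants: 9 methyl (1R,2R,3R)-2-formyl-1-methyl-3-(triethylsilyloxy)cyclopentane-1-carboxylate; 13 B-(2-methylallyl)diisopinocampheylborane derived from (−)-α-pinene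
Product: 15 (3R,3aR,4R,6aR)-4-hydroxy-6a-methyl-3-(2-methylallyl)hexahydro-1H-cyclopenta[c]furan-1-one, via hydroxy ester 14 (not isolated)
Conditions: Et2O, −78 °C; then NaOH (3 M), H2O2 (30 %), 0 °C → rt; then AcOH–THF–H2O (3:1:1), 40 °C
Reagents that add atoms: none
Why: Brown allylboration through a chair transition state, in which the borane from (−)-α-pinene attacks the Re face to give the (R)-carbinol (future C-4) under reagent control; acid then removes the silyl group and the cis hydroxy ester closes to the γ-lactone.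

**Step 10**
Reactants: 15 (3R,3aR,4R,6aR)-4-hydroxy-6a-methyl-3-(2-methylallyl)hexahydro-1H-cyclopenta[c]furan-1-one
Product: 16 (3R,3aS,6aR)-6a-methyl-3-(2-methylallyl)tetrahydro-1H-cyclopenta[c]furan-1,4(5H)-dione
Conditions: Dess–Martin periodinane, CH2Cl2, rt
Reagents that add atoms: none
Why: Dess–Martin oxidation of the secondary alcohol; the cis-fused lactone locks the α-stereocentre because a trans-fused bicyclo[3.3.0] system is too strained to form.

**Step 11**
Reactants: 16 (3R,3aS,6aR)-6a-methyl-3-(2-methylallyl)tetrahydro-1H-cyclopenta[c]furan-1,4(5H)-dione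
Product: 17 (3R,3aS,4R,6aR)-4-hydroxy-4-isopropyl-6a-methyl-3-(2-methylallyl)hexahydro-1H-cyclopenta[c]furan-1-one
Conditions: iPrMgCl, CeCl3 (anhydrous), THF, −78 °C; aq. NH4Cl
Reagents that add atoms: isopropylmagnesium chloride, CC(C)[Mg]Cl
Why: Organocerium 1,2-addition (low basicity avoids enolisation and β-elimination) on the convex face of the cis-bicyclic keto lactone, placing isopropyl cis to the ring-fusion hydrogen and methyl and the hydroxyl on the lactone side (future C-3); the lactone is untouched at −78 °C.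

**Step 12**
Reactants: 17 (3R,3aS,4R,6aR)-4-hydroxy-4-isopropyl-6a-methyl-3-(2-methylallyl)hexahydro-1H-cyclopenta[c]furan-1-one
Product: 18 1-[(1R,2S,3R)-3-hydroxy-2-[(1R)-1-hydroxy-3-methylbut-3-en-1-yl]-1-methyl-3-(propan-2-yl)cyclopentyl]prop-2-en-1-one
Conditions: CH2=CHMgBr (2.2 equiv), THF, −78 °C; quench at −78 °C with aq. NH4Cl
Reagents that add atoms: vinylmagnesium bromide, C=C[Mg]Br
Why: Single Grignard addition to the lactone (acyl substitution), since the magnesium hemiketalate survives at −78 °C and releases the enone only on work-up; the product equilibrates with its cyclic hemiketal and is used directly.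

**Step 13**
Reactants: 19 4-hydroxybenzoic acid
Product: 20 tert-butyldimethylsilyl 4-(tert-butyldimethylsilyloxy)benzoate
Conditions: TBSCl (2.2 equiv), imidazole, DMF, rt
Reagents that add atoms: tert-butyldimethylsilyl chloride, CC(C)(C)[Si](C)(C)Cl
Why: Exhaustive silylation of phenol and acid.

**Step 14**
Reactants: 20 tert-butyldimethylsilyl 4-(tert-butyldimethylsilyloxy)benzoate
Product: 21 4-(tert-butyldimethylsilyloxy)benzoic acid
Conditions: AcOH–THF–H2O (3:1:1), rt
Reagents that add atoms: none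
Why: The silyl ester hydrolyses far faster than the aryl silyl ether under mild aqueous acid.

**Step 15**
Reactants: 21 4-(tert-butyldimethylsilyloxy)benzoic acid
Product: 22 4-(tert-butyldimethylsilyloxy)benzoyl chloride
Conditions: (COCl)2, DMF (cat.), CH2Cl2, 0 °C → rt
Reagents that add atoms: oxalyl chloride, ClC(=O)C(=O)Cl
Why: Vilsmeier-type acid chloride formation under conditions that leave the aryl silyl ether intact.

**Step 16**
Reactants: 18 1-[(1R,2S,3R)-3-hydroxy-2-[(1R)-1-hydroxy-3-methylbut-3-en-1-yl]-1-methyl-3-(propan-2-yl)cyclopentyl]prop-2-en-1-one; 22 4-(tert-butyldimethylsilyloxy)benzoyl chloride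
Product: 23 (1R)-1-[(1S,2R,5R)-2-hydroxy-5-methyl-2-(propan-2-yl)-5-(prop-2-enoyl)cyclopentyl]-3-methylbut-3-en-1-yl 4-[(tert-butyldimethylsilyl)oxy]benzoate
Conditions: Et3N, DMAP (10 mol %), CH2Cl2, 0 °C
Reagents that add atoms: none
Why: DMAP-catalysed acylation of the only secondary hydroxyl, which reacts through the open-chain form; the tertiary alcohol and the hemiketal hydroxyl are inert.

**Step 17**
Reactants: 23 (1R)-1-[(1S,2R,5R)-2-hydroxy-5-methyl-2-(propan-2-yl)-5-(prop-2-enoyl)cyclopentyl]-3-methylbut-3-en-1-yl 4-[(tert-butyldimethylsilyl)oxy]benzoate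
Product: 24 (1R)-1-[(1S,2R,5R)-2-hydroxy-5-[(1R)-1-hydroxyprop-2-en-1-yl]-5-methyl-2-(propan-2-yl)cyclopentyl]-3-methylbut-3-en-1-yl 4-[(tert-butyldimethylsilyl)oxy]benzoate
Conditions: (S)-2-methyl-CBS-oxazaborolidine (1 equiv), catecholborane, toluene, −78 → −40 °C
Reagents that add atoms: none
Why: Corey–Bakshi–Shibata reduction with the quaternary carbon as the large and vinyl as the small group, giving the (R)-allylic alcohol (future C-8) under reagent control; catecholborane does not hydroborate the alkenes at this temperature.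

**Step 18**
Reactants: 25 tiglic acid, (E)-2-methylbut-2-enoic acid
Product: 26 tigloyl chloride, (E)-2-methylbut-2-enoyl chloride
Conditions: (COCl)2, DMF (cat.), CH2Cl2, rt
Reagents that add atoms: oxalyl chloride, ClC(=O)C(=O)Cl
Why: Acid chloride formation; the E isomer is the thermodynamic one, so no geometric leakage is expected.

**Step 19**
Reactants: 24 (1R)-1-[(1S,2R,5R)-2-hydroxy-5-[(1R)-1-hydroxyprop-2-en-1-yl]-5-methyl-2-(propan-2-yl)cyclopentyl]-3-methylbut-3-en-1-yl 4-[(tert-butyldimethylsilyl)oxy]benzoate; 26 tigloyl chloride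
Product: 27 (1R)-1-[(1S,2R,5R)-2-hydroxy-5-methyl-5-[(1R)-1-{[(2E)-2-methylbut-2-enoyl]oxy}prop-2-en-1-yl]-2-(propan-2-yl)cyclopentyl]-3-methylbut-3-en-1-yl 4-[(tert-butyldimethylsilyl)oxy]benzoate
Conditions: Et3N, DMAP (0.3 equiv), CH2Cl2, 0 → 40 °C
Reagents that add atoms: none
Why: Nucleophilic-catalysed acylation of the secondary allylic alcohol; the tertiary alcohol does not react.

**Step 20**
Reactants: 27 (1R)-1-[(1S,2R,5R)-2-hydroxy-5-methyl-5-[(1R)-1-{[(2E)-2-methylbut-2-enoyl]oxy}prop-2-en-1-yl]-2-(propan-2-yl)cyclopentyl]-3-methylbut-3-en-1-yl 4-[(tert-butyldimethylsilyl)oxy]benzoate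
Product: 28 (3R,3aS,4R,8R,8aR)-3-hydroxy-6,8a-dimethyl-8-{[(2E)-2-methylbut-2-enoyl]oxy}-3-(propan-2-yl)-1,2,3,3a,4,5,8,8a-octahydroazulen-4-yl 4-[(tert-butyldimethylsilyl)oxy]benzoate
Conditions: second-generation Grubbs catalyst (10 mol %), toluene (2 mM), 80 °C
Reagents that add atoms: none
Why: Ring-closing metathesis between the vinyl group and the 1,1-disubstituted alkene on cis-disposed arms gives the trisubstituted cycloheptene with loss of ethene; the electron-poor trisubstituted tiglate alkene does not take part.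

**Step 21**
Reactants: 28 (3R,3aS,4R,8R,8aR)-3-hydroxy-6,8a-dimethyl-8-{[(2E)-2-methylbut-2-enoyl]oxy}-3-(propan-2-yl)-1,2,3,3a,4,5,8,8a-octahydroazulen-4-yl 4-[(tert-butyldimethylsilyl)oxy]benzoate
Product: 29 (3R,3aS,4R,8R,8aR)-3-hydroxy-6,8a-dimethyl-8-{[(2E)-2-methylbut-2-enoyl]oxy}-3-(propan-2-yl)-1,2,3,3a,4,5,8,8a-octahydroazulen-4-yl 4-hydroxybenzoate (CNP0273650.8)
Conditions: TBAF, AcOH (1:1), THF, 0 °C
Reagents that add atoms: none
Why: Buffered fluoride cleaves the aryl silyl ether much faster than it touches the two esters, so no acyl migration or hydrolysis is expected.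

## Compound list

1 | methyl 3-oxocyclopent-1-ene-1-carboxylate | COC(=O)C1=CC(=O)CC1 | starting material
2 | methyl (R)-3-hydroxycyclopent-1-ene-1-carboxylate | COC(=O)C1=C[C@H](O)CC1 | intermediate
3 | methyl (R)-3-(triethylsilyloxy)cyclopent-1-ene-1-carboxylate | COC(=O)C1=C[C@H](O[Si](CC)(CC)CC)CC1 | intermediate
4 | trimethylsilyl ketene acetal of methyl (2R,3R)-3-(triethylsilyloxy)-2-vinylcyclopentanecarboxylate (not isolated) | COC(O[Si](C)(C)C)=C1CC[C@@H](O[Si](CC)(CC)CC)[C@@H]1C=C | intermediate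
5 | methyl (2R,3R)-3-(triethylsilyloxy)-2-vinylcyclopentane-1-carboxylate (C-1 epimer mixture) | COC(=O)C1CC[C@@H](O[Si](CC)(CC)CC)[C@@H]1C=C | intermediate
6 | lithium enolate of 5 (not isolated) | COC(O[Li])=C1CC[C@@H](O[Si](CC)(CC)CC)[C@@H]1C=C | intermediate
7 | methyl (1R,2R,3R)-1-methyl-3-(triethylsilyloxy)-2-vinylcyclopentane-1-carboxylate | COC(=O)[C@]1(C)CC[C@@H](O[Si](CC)(CC)CC)[C@@H]1C=C | intermediate
8 | 1,2,4-trioxolane (ozonide) of 7 (not isolated) | COC(=O)[C@]1(C)CC[C@@H](O[Si](CC)(CC)CC)[C@@H]1C1OCOO1 | intermediate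
9 | methyl (1R,2R,3R)-2-formyl-1-methyl-3-(triethylsilyloxy)cyclopentane-1-carboxylate | COC(=O)[C@]1(C)CC[C@@H](O[Si](CC)(CC)CC)[C@@H]1C=O | intermediate
10 | (−)-α-pinene, (1S,5S) | CC1=CC[C@H]2C[C@@H]1C2(C)C | starting material
11 | diisopinocampheylborane derived from (−)-α-pinene | [H]B([C@H]1C[C@H]2C[C@@H]([C@@H]1C)C2(C)C)[C@H]1C[C@H]2C[C@@H]([C@@H]1C)C2(C)C | intermediate
12 | B-methoxydiisopinocampheylborane derived from (−)-α-pinene | COB([C@H]1C[C@H]2C[C@@H]([C@@H]1C)C2(C)C)[C@H]1C[C@H]2C[C@@H]([C@@H]1C)C2(C)C | intermediate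
13 | B-(2-methylallyl)diisopinocampheylborane derived from (−)-α-pinene | CC(=C)CB([C@H]1C[C@H]2C[C@@H]([C@@H]1C)C2(C)C)[C@H]1C[C@H]2C[C@@H]([C@@H]1C)C2(C)C | intermediate
14 | methyl (1R,2S,3R)-2-[(1R)-1-hydroxy-3-methylbut-3-en-1-yl]-1-methyl-3-(triethylsilyloxy)cyclopentane-1-carboxylate (not isolated) | COC(=O)[C@]1(C)CC[C@@H](O[Si](CC)(CC)CC)[C@@H]1[C@H](O)CC(C)=C | intermediate
15 | (3R,3aR,4R,6aR)-4-hydroxy-6a-methyl-3-(2-methylallyl)hexahydro-1H-cyclopenta[c]furan-1-one | O=C1O[C@H](CC(C)=C)[C@H]2[C@H](O)CC[C@@]12C | intermediate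
16 | (3R,3aS,6aR)-6a-methyl-3-(2-methylallyl)tetrahydro-1H-cyclopenta[c]furan-1,4(5H)-dione | O=C1O[C@H](CC(C)=C)[C@H]2C(=O)CC[C@@]12C | intermediate
17 | (3R,3aS,4R,6aR)-4-hydroxy-4-isopropyl-6a-methyl-3-(2-methylallyl)hexahydro-1H-cyclopenta[c]furan-1-one | O=C1O[C@H](CC(C)=C)[C@H]2[C@](O)(C(C)C)CC[C@@]12C | intermediate
18 | 1-[(1R,2S,3R)-3-hydroxy-2-[(1R)-1-hydroxy-3-methylbut-3-en-1-yl]-1-methyl-3-(propan-2-yl)cyclopentyl]prop-2-en-1-one (in equilibrium with its cyclic hemiketal) | C=CC(=O)[C@]1(C)CC[C@@](O)(C(C)C)[C@@H]1[C@H](O)CC(C)=C | intermediate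
19 | 4-hydroxybenzoic acid | OC(=O)c1ccc(O)cc1 | starting material
20 | tert-butyldimethylsilyl 4-(tert-butyldimethylsilyloxy)benzoate | CC(C)(C)[Si](C)(C)OC(=O)c1ccc(O[Si](C)(C)C(C)(C)C)cc1 | intermediate
21 | 4-(tert-butyldimethylsilyloxy)benzoic acid | OC(=O)c1ccc(O[Si](C)(C)C(C)(C)C)cc1 | intermediate
22 | 4-(tert-butyldimethylsilyloxy)benzoyl chloride | ClC(=O)c1ccc(O[Si](C)(C)C(C)(C)C)cc1 | intermediate
23 | (1R)-1-[(1S,2R,5R)-2-hydroxy-5-methyl-2-(propan-2-yl)-5-(prop-2-enoyl)cyclopentyl]-3-methylbut-3-en-1-yl 4-[(tert-butyldimethylsilyl)oxy]benzoate | C=CC(=O)[C@]1(C)CC[C@@](O)(C(C)C)[C@@H]1[C@@H](CC(C)=C)OC(=O)c1ccc(O[Si](C)(C)C(C)(C)C)cc1 | intermediate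
24 | (1R)-1-[(1S,2R,5R)-2-hydroxy-5-[(1R)-1-hydroxyprop-2-en-1-yl]-5-methyl-2-(propan-2-yl)cyclopentyl]-3-methylbut-3-en-1-yl 4-[(tert-butyldimethylsilyl)oxy]benzoate | C=C[C@@H](O)[C@]1(C)CC[C@@](O)(C(C)C)[C@@H]1[C@@H](CC(C)=C)OC(=O)c1ccc(O[Si](C)(C)C(C)(C)C)cc1 | intermediate
25 | tiglic acid, (E)-2-methylbut-2-enoic acid | C/C=C(\C)C(=O)O | starting material
26 | tigloyl chloride, (E)-2-methylbut-2-enoyl chloride | C/C=C(\C)C(=O)Cl | intermediate
27 | (1R)-1-[(1S,2R,5R)-2-hydroxy-5-methyl-5-[(1R)-1-{[(2E)-2-methylbut-2-enoyl]oxy}prop-2-en-1-yl]-2-(propan-2-yl)cyclopentyl]-3-methylbut-3-en-1-yl 4-[(tert-butyldimethylsilyl)oxy]benzoate | C/C=C(\C)C(=O)O[C@H](C=C)[C@]1(C)CC[C@@](O)(C(C)C)[C@@H]1[C@@H](CC(C)=C)OC(=O)c1ccc(O[Si](C)(C)C(C)(C)C)cc1 | intermediate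
28 | (3R,3aS,4R,8R,8aR)-3-hydroxy-6,8a-dimethyl-8-{[(2E)-2-methylbut-2-enoyl]oxy}-3-(propan-2-yl)-1,2,3,3a,4,5,8,8a-octahydroazulen-4-yl 4-[(tert-butyldimethylsilyl)oxy]benzoate | C/C=C(\C)C(=O)O[C@@H]1C=C(C)C[C@@H](OC(=O)c2ccc(O[Si](C)(C)C(C)(C)C)cc2)[C@@H]2[C@@]1(C)CC[C@@]2(O)C(C)C | intermediate
29 | (3R,3aS,4R,8R,8aR)-3-hydroxy-6,8a-dimethyl-8-{[(2E)-2-methylbut-2-enoyl]oxy}-3-(propan-2-yl)-1,2,3,3a,4,5,8,8a-octahydroazulen-4-yl 4-hydroxybenzoate (CNP0273650.8) | C/C=C(\C)C(=O)O[C@@H]1C=C(C)C[C@@H](OC(=O)c2ccc(O)cc2)[C@@H]2[C@@]1(C)CC[C@@]2(O)C(C)C | target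

## Step count and risks

Total step count: 21.
Longest linear sequence: 14 steps (steps 1–5, 9–12, 16, 17, 19, 20, 21). The borane branch (steps 6–8), the aroyl chloride branch (steps 13–15) and the tigloyl chloride branch (step 18) join it at steps 9, 16 and 19.

The three steps most likely to fail, each with one fallback:

**Step 12** (a single vinyl addition to a hindered α-quaternary lactone; over-addition or no reaction). The fallback sets out from 17. Reduce the lactone with iBu2AlH (CH2Cl2, −78 °C) to the lactol F1. Open it with excess CH2=CHMgBr (THF, 0 °C) to the triol F2, formed as both epimers at the new allylic carbinol. Oxidise only the allylic alcohol with MnO2 (CH2Cl2, rt); this comes back to the route at 18.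

**Step 17** (sense and level of induction in the CBS reduction of a vinyl ketone flanked by a quaternary carbon). The fallback sets out from 17. Add ethynylmagnesium bromide (THF, −78 °C) to give the hydroxy ynone F3. Acylate it with 22 (Et3N, DMAP, CH2Cl2) to the ynone ester F4. Reduce with (S)-2-methyl-CBS-oxazaborolidine and catecholborane, where the ethynyl group is unambiguously the small substituent, to the propargylic alcohol F5. Semi-hydrogenate the terminal alkyne (H2, Pd/CaCO3 poisoned with Pb(OAc)2, quinoline, EtOAc); this comes back to the route at 24.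

**Step 20** (metathesis of a neopentylic allylic ester onto a 1,1-disubstituted alkene). The fallback sets out from 24. Close the ring on the free allylic alcohol, whose hydroxyl speeds loading of the ruthenium carbene (second-generation Hoveyda–Grubbs catalyst, toluene, 80 °C), to the bicyclic allylic alcohol F6. Acylate with 26 (Et3N, DMAP, CH2Cl2); this comes back to the route at 28.

## Further compounds

F1 | step 12 | (3R,3aS,4R,6aR)-4-isopropyl-6a-methyl-3-(2-methylallyl)hexahydro-1H-cyclopenta[c]furan-1,4-diol (lactol, both anomers) | OC1O[C@H](CC(C)=C)[C@H]2[C@](O)(C(C)C)CC[C@@]12C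
F2 | step 12 | (1R,2S,3R)-2-[(1R)-1-hydroxy-3-methylbut-3-en-1-yl]-3-(1-hydroxyprop-2-en-1-yl)-3-methyl-1-(propan-2-yl)cyclopentan-1-ol (both epimers at the allylic carbinol) | C=CC(O)[C@]1(C)CC[C@@](O)(C(C)C)[C@@H]1[C@H](O)CC(C)=C
F3 | step 17 | 1-[(1R,2S,3R)-3-hydroxy-2-[(1R)-1-hydroxy-3-methylbut-3-en-1-yl]-1-methyl-3-(propan-2-yl)cyclopentyl]prop-2-yn-1-one | C#CC(=O)[C@]1(C)CC[C@@](O)(C(C)C)[C@@H]1[C@H](O)CC(C)=C
F4 | step 17 | (1R)-1-[(1S,2R,5R)-2-hydroxy-5-methyl-2-(propan-2-yl)-5-(prop-2-ynoyl)cyclopentyl]-3-methylbut-3-en-1-yl 4-[(tert-butyldimethylsilyl)oxy]benzoate | C#CC(=O)[C@]1(C)CC[C@@](O)(C(C)C)[C@@H]1[C@@H](CC(C)=C)OC(=O)c1ccc(O[Si](C)(C)C(C)(C)C)cc1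
F5 | step 17 | (1R)-1-[(1S,2R,5R)-2-hydroxy-5-[(1R)-1-hydroxyprop-2-yn-1-yl]-5-methyl-2-(propan-2-yl)cyclopentyl]-3-methylbut-3-en-1-yl 4-[(tert-butyldimethylsilyl)oxy]benzoate | C#C[C@@H](O)[C@]1(C)CC[C@@](O)(C(C)C)[C@@H]1[C@@H](CC(C)=C)OC(=O)c1ccc(O[Si](C)(C)C(C)(C)C)cc1
F6 | step 20 | (3R,3aS,4R,8R,8aR)-3,8-dihydroxy-6,8a-dimethyl-3-(propan-2-yl)-1,2,3,3a,4,5,8,8a-octahydroazulen-4-yl 4-[(tert-butyldimethylsilyl)oxy]benzoate | O[C@@H]1C=C(C)C[C@@H](OC(=O)c2ccc(O[Si](C)(C)C(C)(C)C)cc2)[C@@H]2[C@@]1(C)CC[C@@]2(O)C(C)C
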